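## The problem

- Compound 22 is a bicyclo[3.3.1]nonane-2,4,9-trione. It is numbered here with C1 as the bridgehead CH, C2–C3–C4 as the enolised three-carbon bridge (benzoyl on C3), C5 as the prenylated quaternary bridgehead, C6 as a CH2, C7 as the CH carrying the second prenyl group, C8 as the CMe2 carbon and C9 as the one-carbon ketone bridge. C1, C9, C5, C6, C7 and C8 thus form a cyclohexanone that the C2–C4 unit spans 1,3-diaxially.
- Of the three stereocentres only two elements are independent, because the bridge forces its two ends to be cis. These are the absolute configuration at C7 and the placing of C4 on C5 trans to the C7 prenyl group (C7 prenyl equatorial and cis to the C5 prenyl group).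
- C7 is the natural controller: once set, it should steer the second substituent entering C5 through the six-membered enolate, and C5 together with the C8 methyl groups then decides the face of C1.
- C5 and C8 are fully substituted carbons next to carbonyl-bearing positions, so the bonds to C5 and C1 have to be made with small, reactive partners and in a fixed order.
- The two trisubstituted alkenes exclude hydrogenation, ozonolysis, electrophilic halogen and strong acid. The dicarbonyl arrays around the quaternary C5 cannot enolise and are open to retro-Claisen cleavage by hard bases. The acidic, chelating acyl-trione is best released last.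
- The enabling feature is that the C4 carbonyl, C3 and the benzoyl carbonyl form a 1,3-diketone, the retron of an isoxazole with C4 as the C=N carbon and the ring oxygen on the benzoyl carbon. That isoxazole is the adduct of a nitrile oxide at C4 and a phenylalkyne whose inner carbon is C3, and the tether C5–C9–C1–C2 has four atoms, so the carbocycle closed is six-membered.
- C2 must be a protected carbinol at ring closure. A C2 ketone would give an ynone 1,3-diketone that closes to a pyranone through the C9 enol, and a free hydroxyl would sit 1,3-diaxial to the nitrile oxide carbon and add to it.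

## Retrosynthesis

**22 to 21 to 20.** The C4–O bond of 22 is traced to the vinylogous amide 21 (hydrolysis) and 21 to the isoxazole 20 by restoring the N–O bond. Against a late C3 benzoylation of a bare trione, this cut brings the aroyl carbon and both flanking heteroatoms in one masked unit and keeps the molecule neutral and non-chelating until the end. The forward steps need an N–O reduction that spares alkenes and a hydrolysis mild enough for the prenyl groups.

**20 to 19 to 18.** The C2 ketone of 20 is taken back to the carbinol 19 and its acetate 18. The precursor is simpler in reactivity: C1 is no longer flanked by two carbonyl groups. The bridgehead position of C1 protects 19 and 18 from retro-aldol cleavage and β-elimination, so deacetylation and oxidation should be uneventful.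

**18 to 16 (through 17).** The C3–C4 bond and the O–C(phenyl) bond are cut together, which opens the six-membered trione ring and the isoxazole and leads to the monocyclic aldoxime 16. Cutting C1–C2 or C1–C9 instead would leave the benzoyl group to be added later. This cut removes two rings and asks only that the dipole 17 and the alkyne sit on cis arms of the cyclohexanone.

**16 to 14 (through 15).** The oxime carbon is traced to the dimethyl acetal of 14. The formyl carbon on the quaternary C5 cannot be enolised and would be attacked by the C1 enolate of another molecule, so it must be masked while the C1 arm is installed. The acetal is small and stable to base.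

**14 to 10 and 11 (through 12 and 13).** The C1–C2 bond (aldol) and one C8–methyl bond (conjugate addition) are cut in the same operation. Methyl cuprate addition to the enone 10 should give the enolate 12 at the hindered C1 and nowhere else. Its aldol adduct 13 with the ynal 11 is acetylated in the flask. This removes the alkyne arm, the acetate and the C8 quaternary carbon at once. The forward reaction must deliver the arm to the face of C1 that carries the acetal on C5.

**10 to 9 to 8 to 6 and 7.** The C5–C4 bond is cut first and the C5–prenyl bond second. The group that enters last at C5 should come in trans to the C7 prenyl group, so the formyl equivalent must be last. On the enone platform C1 is vinylic, so only C5 can be deprotonated in 6 and 8. A saturated 3,3-dimethylcyclohexanone would not give that certainty at the second alkylation.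

**6 to 5 to 4.** The first C8–methyl bond is cut and the enone restored. The annulation below gives a β-unsubstituted enone, and the silyl enol ether 5 fixes the site of dehydrogenation.

**4 to 3 to 1 and 2.** The C1=C8 bond (aldol condensation) and the C6–C7 bond (Michael addition) are cut, leaving two achiral four- and seven-carbon pieces. C7 is set by an amine catalyst. An acid-promoted closure of an open-chain terpenoid dienyl ketone was considered for the same ring and set aside, because a prenyl alkene would compete with the alkene meant to react and the C7 hydrogen would sit beside the cationic centre.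

## Roads not taken

**Alternative 1:** The cut is at C1–C9 and C3–C4, back to the acyclic keto malonate A1. In the forward sense KOtBu would let the C1 enolate attack one of the two diastereotopic esters (closing the carbocycle), and the methyl terminus C3 of the new diketone would attack the other ester to give the trione A2. C3 benzoylation would follow.
- Merits: both rings and all three ring carbonyl groups arise at their final oxidation level in one operation, without protecting groups or unmasking. C1 is acidic when the bridge closes, so its configuration corrects itself.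
- Weak points: the choice between the two esters sets C5 against C7 with only a remote bias, and either choice can go on to a bridged product. After the first closure the diketone is deprotonated at C1, so the second closure needs a C3 carbanion of that enolate, which an alkoxide hardly provides. The non-enolisable dicarbonyl array sits in equilibrating base. A1 holds C7 beside a quaternary carbon in an open chain, where no ring helps to set it.
- Comparison: this road is shorter after its key step (two steps to 22 against four from 18) and needs no nitrogen to be put in and taken out. The chosen plan sets against it that every bond is made irreversibly at a defined site, that C5 is set on a ring by 1,3-induction, and that the benzoyl carbon arrives with the ring closure.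

**Alternative 2:** The cut is at C1–C2 and at one C8–methyl bond, back to the cyclohexenone A3 with a β-methoxyacrylate on C5. Me2CuLi would add to C8 and the C1 enolate would close onto the ester to give the vinylogous ester A4. C3 metalation and benzoylation and O-demethylation would follow.
- Merits: it shares the enone platform of 8 and 10 and the tandem logic of step 8. C1 is trigonal when the ring closes, so the C1 face problem of the chosen plan does not exist. A4 is a proven substrate type for C3 acylation.
- Weak points: the β-methoxyacrylate is itself a cuprate acceptor (addition–elimination at C4) and is less hindered than the β,β-disubstituted enone. As a vinylogous carbonate it is a poor acylating agent for a hindered enolate next to CMe2. Three steps remain after the key step.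
- Comparison: on step count this road is shorter, by about three steps, and it is better on the C1 question. The chosen plan sets against it that the enolate 12 meets a very reactive aldehyde with no second acceptor present, and that no separate benzoylation is needed.

**Alternative 3:** The cut is at C1–C2, back to the silyl enol ether A5 with a bromo-ynone on C5. With [(tBu)2(2-biphenylyl)P]Au(NCMe)SbF6 the enol silane would attack C2 of the gold-activated alkyne in the 6-endo-dig mode to give the bromo enone A6. Exchange of bromide for oxygen, C3 benzoylation and unmasking would follow.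
- Merits: the ring closure is catalytic, neutral and mild, and C1 is again trigonal.
- Weak points: A6 lacks the C2 oxygen and the C3 acyl group, so at least three further steps are needed. The C5 prenyl alkene and the ynone form a 1,6-enyne, a standard partner for gold-catalysed enyne cycloisomerisation. The 6-endo against 5-exo outcome rests on the ligand. The bromo-ynone must be built on a quaternary carbon.
- Comparison: the step count is similar, and this road is better in needing no stoichiometric oxidant and no C1 control. The chosen plan sets against it that one ring closure delivers the C2 oxygen, the benzoyl group and the C4 oxygen together, and that the nitrile oxide cannot reach either prenyl alkene for geometric reasons.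

Key step: step 10

Assumption: 5-methylhex-4-enal (1) is treated as a purchasable aldehyde, and the trione 22 is taken as one compound in whichever enol form it is drawn.

## Route

Step 1
Reactants: 1 5-methylhex-4-enal; 2 but-3-en-2-one
Product: 3 (S)-2-(3-methylbut-2-en-1-yl)-5-oxohexanal
Conditions: (S)-α,α-diphenylprolinol methyl ether (5 mol %), ethyl 3,4-dihydroxybenzoate (20 mol %), neat, 4 °C
Reagents that add atoms: none
Why: Enamine-catalysed Michael addition of an aldehyde to a vinyl ketone; the E-enamine of 1 is shielded on one face by the diphenyl(methoxy)methyl group, so the enone should be attacked from the open face, which sets the future C7 as (S) in 3 with high enantiomeric excess expected.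

Step 2
Reactants: 3 (S)-2-(3-methylbut-2-en-1-yl)-5-oxohexanal
Product: 4 (S)-4-(3-methylbut-2-en-1-yl)cyclohex-2-en-1-one
Conditions: LiOH, iPrOH, 23 °C
Reagents that add atoms: none
Why: Intramolecular aldol condensation of the methyl ketone onto the aldehyde with loss of water; only the methyl enolate can form a six-membered ring, and the stereocentre becomes the γ-carbon of the enone, which mild base should leave intact.

Step 3
Reactants: 4 (S)-4-(3-methylbut-2-en-1-yl)cyclohex-2-en-1-one
Product: 5 trimethyl{[(3S,4S)-3-methyl-4-(3-methylbut-2-en-1-yl)cyclohex-1-en-1-yl]oxy}silane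
Conditions: Me2CuLi, Me3SiCl, THF, −78 °C
Reagents that add atoms: lithium dimethylcuprate, [Li+].C[Cu-]C; chlorotrimethylsilane, C[Si](C)(C)Cl
Why: Silyl-chloride-accelerated conjugate addition of a Gilman cuprate with trapping of the enolate; the methyl group should enter anti to the neighbouring prenyl group (this centre is erased in step 4), and the regiodefined silyl enol ether prepares the dehydrogenation.

Step 4
Reactants: 5 trimethyl{[(3S,4S)-3-methyl-4-(3-methylbut-2-en-1-yl)cyclohex-1-en-1-yl]oxy}silane
Product: 6 (S)-3-methyl-4-(3-methylbut-2-en-1-yl)cyclohex-2-en-1-one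
Conditions: Pd(OAc)2 (1 equiv), MeCN, 23 °C
Reagents that add atoms: none
Why: Saegusa–Ito oxidation: palladation at the enol ether carbon and β-hydride elimination of the hydrogen on the methyl-bearing carbon give the 3-methyl enone; no base is present, so the γ-stereocentre should be retained, and the isolated trisubstituted alkene is not attacked at room temperature.

Step 5
Reactants: 6 (S)-3-methyl-4-(3-methylbut-2-en-1-yl)cyclohex-2-en-1-one; 7 1-bromo-3-methylbut-2-ene
Product: 8 (4R)-3-methyl-4,6-bis(3-methylbut-2-en-1-yl)cyclohex-2-en-1-one (both C6 epimers)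
Conditions: LiN(iPr)2, THF, −78 °C; then 7, −78 → 0 °C
Reagents that add atoms: none
Why: Kinetic α′-deprotonation of an enone and SN2 alkylation with an allylic bromide; the other α-carbon is vinylic, so only the future C5 can react, and the new centre is made planar again in step 6.

Step 6
Reactants: 8 (4R)-3-methyl-4,6-bis(3-methylbut-2-en-1-yl)cyclohex-2-en-1-one
Product: 9 trimethyl{[(4R)-5-methyl-2,4-bis(3-methylbut-2-en-1-yl)cyclohexa-1,5-dien-1-yl]oxy}silane
Conditions: LiN(iPr)2, THF, −78 °C; Me3SiCl
Reagents that add atoms: chlorotrimethylsilane, C[Si](C)(C)Cl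
Why: A second kinetic α′-deprotonation and O-silylation give the cross-conjugated silyl dienol ether, in which both C6 epimers of 8 converge on one planar C5.

Step 7
Reactants: 9 trimethyl{[(4R)-5-methyl-2,4-bis(3-methylbut-2-en-1-yl)cyclohexa-1,5-dien-1-yl]oxy}silane
Product: 10 (4R,6S)-6-(dimethoxymethyl)-3-methyl-4,6-bis(3-methylbut-2-en-1-yl)cyclohex-2-en-1-one
Conditions: HC(OMe)3, Me3SiOTf (10 mol %), CH2Cl2, −78 °C
Reagents that add atoms: trimethyl orthoformate, COC(OC)OC
Why: Mukaiyama-type addition of a silyl enol ether to the dimethoxycarbenium ion formed from the orthoformate; the electrophile should enter C5 on the face away from the C7 prenyl group (axial attack if that group is pseudoequatorial, plain shielding if it is pseudoaxial), which places the formyl carbon trans and the two prenyl groups cis as in 22.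

Step 8
Reactants: 10 (4R,6S)-6-(dimethoxymethyl)-3-methyl-4,6-bis(3-methylbut-2-en-1-yl)cyclohex-2-en-1-one; 11 3-phenylprop-2-ynal
Product: 14 1-[(1R,3S,5R)-3-(dimethoxymethyl)-6,6-dimethyl-3,5-bis(3-methylbut-2-en-1-yl)-2-oxocyclohexyl]-3-phenylprop-2-yn-1-yl acetate (both carbinol epimers), via lithium enolate 12 (not isolated), via lithium aldolate 13 (not isolated)
Conditions: Me2CuLi (1.1 equiv), Et2O, −40 → 0 °C; 11 (2 equiv), THF, −78 °C; Ac2O, −78 → −20 °C
Reagents that add atoms: lithium dimethylcuprate, [Li+].C[Cu-]C; acetic anhydride, CC(=O)OC(C)=O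
Why: Tandem cuprate conjugate addition, aldol addition and O-acylation: the methyl group completes the CMe2 carbon C8 and gives the C9–C1 enolate regiospecifically, which adds 1,2 to the reactive ynal, and the aldolate is capped cold before it can revert. The aldehyde should approach C1 anti to the pseudoaxial C8 methyl group, the face on which an acetal oxygen can also hold lithium, so the new arm ends up cis to the acetal carbon. The carbinol centre forms as a mixture that is of no consequence.

Step 9
Reactants: 14 1-[(1R,3S,5R)-3-(dimethoxymethyl)-6,6-dimethyl-3,5-bis(3-methylbut-2-en-1-yl)-2-oxocyclohexyl]-3-phenylprop-2-yn-1-yl acetate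
Product: 16 (E)-oxime of (1S,3R,5R)-3-(1-acetoxy-3-phenylprop-2-yn-1-yl)-4,4-dimethyl-1,5-bis(3-methylbut-2-en-1-yl)-2-oxocyclohexane-1-carbaldehyde, via keto aldehyde 15 (not isolated)
Conditions: Et3SiOTf, 2,4,6-collidine, CH2Cl2, 0 °C; H2O; then NH2OH·HCl, NaOAc, MeOH, 23 °C
Reagents that add atoms: hydroxylamine hydrochloride, NO.Cl
Why: Silyl-triflate/collidine cleavage of a dimethyl acetal through a collidinium N,O-acetal that water turns into the aldehyde, followed by oxime condensation; the non-enolisable keto aldehyde is not stored, hydroxylamine should react at the aldehyde far faster than at the doubly flanked C9 ketone, and the ester oxygen on C2 cannot take part at C4 as an ether or hydroxyl oxygen would.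

Step 10
Reactants: 16 (E)-oxime of (1S,3R,5R)-3-(1-acetoxy-3-phenylprop-2-yn-1-yl)-4,4-dimethyl-1,5-bis(3-methylbut-2-en-1-yl)-2-oxocyclohexane-1-carbaldehyde
Product: 18 (1R,5S,7R)-2-acetoxy-8,8-dimethyl-5,7-bis(3-methylbut-2-en-1-yl)bicyclo[3.3.1]nonan-9-one with a 5-phenylisoxazole fused across C3–C4 (nitrogen on C4; both C2 epimers), via nitrile oxide 17 (not isolated)
Conditions: PhI(OAc)2, CF3CO2H (cat.), MeOH, 0 → 23 °C, 0.005 M
Reagents that add atoms: none
Why: PhI(OAc)2 dehydrogenates the aldoxime to the nitrile oxide 17 (ligand exchange at iodine, then loss of iodobenzene and acetic acid). The dipole carbon C4 and the alkyne sit on 1,3-diaxial arms of the preferred chair (both prenyl groups equatorial), four atoms apart, and should combine in a concerted (3+2) cycloaddition in which C4 bonds to C3 and the dipole oxygen to the phenyl-bearing carbon. The closest known reaction type is the intramolecular nitrile oxide–alkyne (or –allene) cycloaddition that gives carbocycle-fused isoxazoles. The six-membered ring C1–C2–C3–C4–C5–C9 closes in the 6-exo-dig sense with respect to the alkyne, and the isoxazole is the five-membered ring of the cycloaddition itself, fused along C3–C4. No stereocentre is created, C1, C5 and C7 are not touched under these non-basic conditions, and either acetoxy epimer serves. Regiochemistry is fixed by the tether, since the reverse orientation would need a far more strained bridged ring. The C5 prenyl alkene cannot be reached (a four-membered ring would result) and the C7 prenyl alkene lies equatorial on the opposite face; dimerisation is slow for a nitrile oxide on a quaternary carbon and is further held back by dilution. The acetate keeps the C2 oxygen from adding to the nitrile oxide and keeps C2 below the ketone level that would invite pyranone formation.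

Step 11
Reactants: 18 (1R,5S,7R)-2-acetoxy-8,8-dimethyl-5,7-bis(3-methylbut-2-en-1-yl)bicyclo[3.3.1]nonan-9-one with a 5-phenylisoxazole fused across C3–C4
Product: 19 (1R,5S,7R)-2-hydroxy-8,8-dimethyl-5,7-bis(3-methylbut-2-en-1-yl)bicyclo[3.3.1]nonan-9-one with a 5-phenylisoxazole fused across C3–C4 (both C2 epimers)
Conditions: K2CO3, MeOH, 23 °C
Reagents that add atoms: none
Why: Base-catalysed transesterification of a secondary acetate; retro-aldol opening or β-elimination of the β-oxygenated ketone would need a bridgehead enolate and is therefore excluded, and the 3,5-disubstituted isoxazole is stable to carbonate.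

Step 12
Reactants: 19 (1R,5S,7R)-2-hydroxy-8,8-dimethyl-5,7-bis(3-methylbut-2-en-1-yl)bicyclo[3.3.1]nonan-9-one with a 5-phenylisoxazole fused across C3–C4
Product: 20 8,8-dimethyl-5,7-bis(3-methylbut-2-en-1-yl)bicyclo[3.3.1]nonane-2,9-dione with a 5-phenylisoxazole fused across C3–C4 (C1, C5 and C7 unchanged)
Conditions: Dess–Martin periodinane, CH2Cl2, 23 °C
Reagents that add atoms: none
Why: Dess–Martin oxidation of a secondary alcohol next to a heteroarene; the C1 hydrogen between the two ketones is a bridgehead hydrogen and cannot enolise, so C1 is safe, and both carbinol epimers converge.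

Step 13
Reactants: 20 8,8-dimethyl-5,7-bis(3-methylbut-2-en-1-yl)bicyclo[3.3.1]nonane-2,9-dione with a 5-phenylisoxazole fused across C3–C4
Product: 21 4-amino-3-benzoyl-8,8-dimethyl-5,7-bis(3-methylbut-2-en-1-yl)bicyclo[3.3.1]non-3-ene-2,9-dione
Conditions: Mo(CO)6, MeCN/H2O, 80 °C
Reagents that add atoms: none
Why: Reductive N–O cleavage of an isoxazole by Mo(CO)6 in wet acetonitrile gives the vinylogous amide; the reagent should not reduce the alkenes or the ketones.

Step 14
Reactants: 21 4-amino-3-benzoyl-8,8-dimethyl-5,7-bis(3-methylbut-2-en-1-yl)bicyclo[3.3.1]non-3-ene-2,9-dione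
Product: 22 (1R,5R,7R)-3-benzoyl-2-hydroxy-8,8-dimethyl-5,7-bis(3-methylbut-2-en-1-yl)bicyclo[3.3.1]non-2-ene-4,9-dione (CNP0187053.1)
Conditions: 1 M aq. HCl, THF, 45 °C
Reagents that add atoms: water, O
Why: Acid hydrolysis of a vinylogous amide (O-protonation, addition of water at C4, loss of ammonia) releases the C4 carbonyl and gives the enolised 3-benzoyl trione; dilute acid at moderate temperature should leave the prenyl groups unchanged.

## Compound list

1 | 5-methylhex-4-enal | CC(C)=CCCC=O | starting material
2 | but-3-en-2-one (methyl vinyl ketone) | CC(=O)C=C | starting material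
3 | (S)-2-(3-methylbut-2-en-1-yl)-5-oxohexanal | CC(C)=CC[C@@H](C=O)CCC(C)=O | intermediate
4 | (S)-4-(3-methylbut-2-en-1-yl)cyclohex-2-en-1-one | CC(C)=CC[C@@H]1CCC(=O)C=C1 | intermediate
5 | trimethyl{[(3S,4S)-3-methyl-4-(3-methylbut-2-en-1-yl)cyclohex-1-en-1-yl]oxy}silane (methyl trans to prenyl) | CC(C)=CC[C@@H]1CCC(O[Si](C)(C)C)=C[C@H]1C | intermediate
6 | (S)-3-methyl-4-(3-methylbut-2-en-1-yl)cyclohex-2-en-1-one | CC(C)=CC[C@@H]1CCC(=O)C=C1C | intermediate
7 | 1-bromo-3-methylbut-2-ene (prenyl bromide) | CC(C)=CCBr | starting material
8 | (4R)-3-methyl-4,6-bis(3-methylbut-2-en-1-yl)cyclohex-2-en-1-one, both C6 epimers | CC(C)=CC[C@@H]1CC(CC=C(C)C)C(=O)C=C1C | intermediate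
9 | trimethyl{[(4R)-5-methyl-2,4-bis(3-methylbut-2-en-1-yl)cyclohexa-1,5-dien-1-yl]oxy}silane | CC(C)=CC[C@@H]1CC(CC=C(C)C)=C(O[Si](C)(C)C)C=C1C | intermediate
10 | (4R,6S)-6-(dimethoxymethyl)-3-methyl-4,6-bis(3-methylbut-2-en-1-yl)cyclohex-2-en-1-one (prenyl groups cis) | CC(C)=CC[C@@H]1C[C@@](CC=C(C)C)(C(OC)OC)C(=O)C=C1C | intermediate
11 | 3-phenylprop-2-ynal | O=CC#Cc1ccccc1 | starting material
12 | lithium enolate (toward C6 of the ring, C1 of the target) of (2S,4R)-2-(dimethoxymethyl)-5,5-dimethyl-2,4-bis(3-methylbut-2-en-1-yl)cyclohexan-1-one, formed in the flask | CC(C)=CC[C@@H]1C[C@@](CC=C(C)C)(C(OC)OC)C([O-])=CC1(C)C.[Li+] | intermediate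
13 | lithium alkoxide of (2S,4R,6R)-2-(dimethoxymethyl)-6-(1-hydroxy-3-phenylprop-2-yn-1-yl)-5,5-dimethyl-2,4-bis(3-methylbut-2-en-1-yl)cyclohexan-1-one, formed in the flask | CC(C)=CC[C@@H]1C[C@@](CC=C(C)C)(C(OC)OC)C(=O)[C@@H](C([O-])C#Cc2ccccc2)C1(C)C.[Li+] | intermediate
14 | 1-[(1R,3S,5R)-3-(dimethoxymethyl)-6,6-dimethyl-3,5-bis(3-methylbut-2-en-1-yl)-2-oxocyclohexyl]-3-phenylprop-2-yn-1-yl acetate, both carbinol epimers | CC(C)=CC[C@@H]1C[C@@](CC=C(C)C)(C(OC)OC)C(=O)[C@@H](C(OC(C)=O)C#Cc2ccccc2)C1(C)C | intermediate
15 | (1S,3R,5R)-3-(1-acetoxy-3-phenylprop-2-yn-1-yl)-4,4-dimethyl-1,5-bis(3-methylbut-2-en-1-yl)-2-oxocyclohexane-1-carbaldehyde, formed in the flask | CC(C)=CC[C@@H]1C[C@@](CC=C(C)C)(C=O)C(=O)[C@@H](C(OC(C)=O)C#Cc2ccccc2)C1(C)C | intermediate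
16 | (E)-oxime of 15 (precursor of the key step) | CC(C)=CC[C@@H]1C[C@@](CC=C(C)C)(/C=N/O)C(=O)[C@@H](C(OC(C)=O)C#Cc2ccccc2)C1(C)C | intermediate
17 | (1S,3R,5R)-3-(1-acetoxy-3-phenylprop-2-yn-1-yl)-4,4-dimethyl-1,5-bis(3-methylbut-2-en-1-yl)-2-oxocyclohexane-1-carbonitrile oxide, formed in the flask | CC(C)=CC[C@@H]1C[C@@](CC=C(C)C)(C#[N+][O-])C(=O)[C@@H](C(OC(C)=O)C#Cc2ccccc2)C1(C)C | intermediate
18 | (1R,5S,7R)-2-acetoxy-8,8-dimethyl-5,7-bis(3-methylbut-2-en-1-yl)bicyclo[3.3.1]nonan-9-one with a 5-phenylisoxazole fused across C3–C4 (nitrogen on C4), both C2 epimers (product of the key step) | CC(C)=CC[C@@H]1C[C@@]2(CC=C(C)C)c3noc(-c4ccccc4)c3C(OC(C)=O)[C@H](C2=O)C1(C)C | intermediate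
19 | (1R,5S,7R)-2-hydroxy analogue of 18, both C2 epimers | CC(C)=CC[C@@H]1C[C@@]2(CC=C(C)C)c3noc(-c4ccccc4)c3C(O)[C@H](C2=O)C1(C)C | intermediate
20 | 8,8-dimethyl-5,7-bis(3-methylbut-2-en-1-yl)bicyclo[3.3.1]nonane-2,9-dione with a 5-phenylisoxazole fused across C3–C4 | CC(C)=CC[C@@H]1C[C@@]2(CC=C(C)C)c3noc(-c4ccccc4)c3C(=O)[C@H](C2=O)C1(C)C | intermediate
21 | 4-amino-3-benzoyl-8,8-dimethyl-5,7-bis(3-methylbut-2-en-1-yl)bicyclo[3.3.1]non-3-ene-2,9-dione | CC(C)=CC[C@@H]1C[C@@]2(CC=C(C)C)C(N)=C(C(=O)c3ccccc3)C(=O)[C@H](C2=O)C1(C)C | intermediate
22 | (1R,5R,7R)-3-benzoyl-2-hydroxy-8,8-dimethyl-5,7-bis(3-methylbut-2-en-1-yl)bicyclo[3.3.1]non-2-ene-4,9-dione (CNP0187053.1) | CC(C)=CC[C@@H]1C[C@@]2(CC=C(C)C)C(=O)C(C(=O)c3ccccc3)=C(O)[C@H](C2=O)C1(C)C | target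

## Step count and least certain steps

Total step count: 14. Longest linear sequence: 14 steps (from 1 and 2 to 22; 7 and 11 enter on the way).

**Step 10 (key step).** The most likely failure is loss of the nitrile oxide to dimerisation or to addition of methanol, because the linear dipole and the linear alkyne must both bend to meet across the bridge and ring closure may be slow. The fallback keeps the same two bonds but changes the dipolarophile. It sets out from 16: semi-hydrogenation (H2, Pd on CaCO3 poisoned with Pb(OAc)2, quinoline) would give the (Z)-alkenyl oxime F1. Oxidation with PhI(OAc)2 would give the nitrile oxide F2, which should add to the more pliable cis-alkene to give the isoxazoline F3. Dehydrogenation of F3 with DDQ (or MnO2) returns to 18.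

**Step 8.** The most likely failure is poor facial selectivity at C1: both faces of enolate 12 carry an axial group (the C8 methyl on one, the C5 acetal on the other), and an arm delivered opposite the acetal gives a C1 epimer whose arms are trans and cannot be joined in step 10. The fallback sets C1 by protonation instead of by C–C bond formation. It sets out from 10: the same cuprate–aldol sequence, quenched with acid instead of Ac2O, would give the C1-epimeric aldol F4. Two equivalents of LiN(iPr)2 at −78 °C would give the alkoxide enolate F5, which cannot eliminate because an alkoxide is a poor leaving group. A hindered phenol should then protonate C1 from the same open face that the aldehyde used, which puts the arm on the acetal side and gives the cis aldol F6. Acetylation of F6 (Ac2O, 4-dimethylaminopyridine, pyridine, 0 °C) returns to 14.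

**Step 7.** The most likely failure is poor or reversed facial selectivity at C5, since the controlling centre C7 is 1,3-related and the carbenium ion is small; the C5 epimer would lead into the C7-epimeric series. The fallback reverses the order of the two C5 substitutions, which inverts the sense at C5 because the second group takes the face the first order gave to the acetal carbon. It sets out from 6: LiN(iPr)2 and Me3SiCl would give the silyl dienol ether F7, HC(OMe)3 with catalytic Me3SiOTf the mono-substituted acetal F8, and LiN(iPr)2 followed by 7 returns to 10.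

**Step 14.** The most likely failure is sluggish hydrolysis, because the amino group of 21 is part of a push–pull system with two acyl groups and sits beside a quaternary carbon; forcing acid would endanger the prenyl groups (hydration, or closure of the enol onto the C5 prenyl group). The fallback hydrolyses before the C2 ketone is in place. It sets out from 19: Mo(CO)6 in wet acetonitrile would give the amino enone F9, whose only acceptor is the benzoyl group and which should hydrolyse in 0.5 M aq. HCl at 23 °C to the hydroxy diketone F10. Oxidation of the C2 carbinol of F10, which is allylic to the enol double bond, with MnO2 returns to 22.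

## Further compounds

F1 | step 10 | (Z)-alkenyl analogue of 16: (E)-oxime carrying a (Z)-1-acetoxy-3-phenylprop-2-en-1-yl arm | CC(C)=CC[C@@H]1C[C@@](CC=C(C)C)(/C=N/O)C(=O)[C@@H](C(OC(C)=O)/C=C\c2ccccc2)C1(C)C
F2 | step 10 | nitrile oxide derived from F1 | CC(C)=CC[C@@H]1C[C@@](CC=C(C)C)(C#[N+][O-])C(=O)[C@@H](C(OC(C)=O)/C=C\c2ccccc2)C1(C)C
F3 | step 10 | isoxazoline analogue of 18 (4,5-dihydroisoxazole, ring hydrogens cis) | CC(C)=CC[C@@H]1C[C@@]2(CC=C(C)C)C3=NOC(c4ccccc4)C3C(OC(C)=O)[C@H](C2=O)C1(C)C
F4 | step 8 | (2S,4R,6S)-2-(dimethoxymethyl)-6-(1-hydroxy-3-phenylprop-2-yn-1-yl)-5,5-dimethyl-2,4-bis(3-methylbut-2-en-1-yl)cyclohexan-1-one (C1 epimer of the free aldol) | CC(C)=CC[C@@H]1C[C@@](CC=C(C)C)(C(OC)OC)C(=O)[C@H](C(O)C#Cc2ccccc2)C1(C)C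
F5 | step 8 | dilithium alkoxide enolate of F4 | CC(C)=CC[C@@H]1C[C@@](CC=C(C)C)(C(OC)OC)C([O-])=C(C([O-])C#Cc2ccccc2)C1(C)C.[Li+].[Li+]
F6 | step 8 | (2S,4R,6R)-2-(dimethoxymethyl)-6-(1-hydroxy-3-phenylprop-2-yn-1-yl)-5,5-dimethyl-2,4-bis(3-methylbut-2-en-1-yl)cyclohexan-1-one (free alcohol of 14) | CC(C)=CC[C@@H]1C[C@@](CC=C(C)C)(C(OC)OC)C(=O)[C@@H](C(O)C#Cc2ccccc2)C1(C)C
F7 | step 7 | trimethyl{[(4R)-5-methyl-4-(3-methylbut-2-en-1-yl)cyclohexa-1,5-dien-1-yl]oxy}silane | CC(C)=CC[C@@H]1CC=C(O[Si](C)(C)C)C=C1C
F8 | step 7 | (4R)-6-(dimethoxymethyl)-3-methyl-4-(3-methylbut-2-en-1-yl)cyclohex-2-en-1-one, both C6 epimers | CC(C)=CC[C@@H]1CC(C(OC)OC)C(=O)C=C1C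
F9 | step 14 | 4-amino-3-benzoyl-2-hydroxy-8,8-dimethyl-5,7-bis(3-methylbut-2-en-1-yl)bicyclo[3.3.1]non-3-en-9-one | CC(C)=CC[C@@H]1C[C@@]2(CC=C(C)C)C(N)=C(C(=O)c3ccccc3)C(O)[C@H](C2=O)C1(C)C
F10 | step 14 | 3-benzoyl-2,4-dihydroxy-8,8-dimethyl-5,7-bis(3-methylbut-2-en-1-yl)bicyclo[3.3.1]non-3-en-9-one (enol form of the 2-hydroxy diketone) | CC(C)=CC[C@@H]1C[C@@]2(CC=C(C)C)C(O)=C(C(=O)c3ccccc3)C(O)[C@H](C2=O)C1(C)C
A1 | alternative 1 | dimethyl 2-[(2R)-3,3-dimethyl-2-(3-methylbut-2-en-1-yl)-5-oxohexyl]-2-(3-methylbut-2-en-1-yl)propanedioate | CC(C)=CC[C@H](CC(CC=C(C)C)(C(=O)OC)C(=O)OC)C(C)(C)CC(C)=O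
A2 | alternative 1 | 8,8-dimethyl-5,7-bis(3-methylbut-2-en-1-yl)bicyclo[3.3.1]nonane-2,4,9-trione | CC(C)=CC[C@@H]1C[C@@]2(CC=C(C)C)C(=O)CC(=O)[C@H](C2=O)C1(C)C
A3 | alternative 2 | methyl 3-methoxy-3-[4-methyl-1,5-bis(3-methylbut-2-en-1-yl)-2-oxocyclohex-3-en-1-yl]prop-2-enoate | CC(C)=CC[C@@H]1C[C@@](CC=C(C)C)(C(OC)=CC(=O)OC)C(=O)C=C1C
A4 | alternative 2 | 4-methoxy-8,8-dimethyl-5,7-bis(3-methylbut-2-en-1-yl)bicyclo[3.3.1]non-3-ene-2,9-dione | CC(C)=CC[C@@H]1C[C@@]2(CC=C(C)C)C(OC)=CC(=O)[C@H](C2=O)C1(C)C
A5 | alternative 3 | 3-bromo-1-[2-(tert-butyldimethylsilyloxy)-4,4-dimethyl-1,5-bis(3-methylbut-2-en-1-yl)cyclohex-2-en-1-yl]prop-2-yn-1-one | CC(C)=CC[C@@H]1C[C@@](CC=C(C)C)(C(=O)C#CBr)C(O[Si](C)(C)C(C)(C)C)=CC1(C)C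
A6 | alternative 3 | 2-bromo-8,8-dimethyl-5,7-bis(3-methylbut-2-en-1-yl)bicyclo[3.3.1]non-2-ene-4,9-dione | CC(C)=CC[C@@H]1C[C@@]2(CC=C(C)C)C(=O)C=C(Br)[C@H](C2=O)C1(C)C
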